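Ring C is traced back to a four-carbon squarate unit. Its para oxygens at C2 and C5, the C3 oxygen and the C4 hydrogen, flanking furan carbons C1 and C6, match 3-isopropoxycyclobutenedione attached to C1 of a benzofuran that already carries rings A, B and E. One thermal operation opens the 4-silyloxycyclobutenone to a dienylketene and closes it onto the furan C1=C6 double bond, forging the C5–C6 bond and the whole aromatic ring C with C2–O (silyl ether) and C5–O (free phenol) told apart. The precursor is the racemic tert-butyldimethylsilyl-protected adduct of the C1-lithiated, methyl-protected dibenzodioxin-fused benzofuran and the semisquarate; ring D follows by O-arylation.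

Key step: step 17

Position labels: ring A is the dioxin benzene carrying ring E, its carbons counted in order as positions 1 to 6 of ring A (position 1 C–O–ring E, position 2 C–OR, position 3 C–H, position 4 C–OR, position 5 C–O joined to position 6 of ring B, position 6 C–O joined to position 1 of ring B). Ring B is the central benzene, counted likewise (position 1 C–O to ring A, position 2 C–OR, position 3 C–H, position 4 furan C–O, position 5 furan-fused carbon, position 6 C–O to ring A). Ring C is the outer benzofuran benzene (C1 furan C–O, C2 C–O–ring D, C3 C–OR, C4 C–H, C5 C–OR, C6 bonded to position 5 of ring B). Rings D and E are the 3,5-dioxygenated phenoxy groups on C2 and on position 1 of ring A.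

Assumption: the target has no stereocentre; intermediates with one stereocentre (23, 27, 30, 31, 33) are racemic and drawn as one enantiomer, and enol ether 21 is an E/Z mixture drawn as E.

**Rings A and E (steps 1–5)**

Step 1
Reactants: 1 1,5-dibromo-2,4-dimethoxybenzene
Product: 4 2,6-dibromo-3,5-dimethoxyphenol, via aryllithium 2 (not isolated), via boronate ester 3 (not isolated)
Conditions: LiN(iPr)2, THF, −78 °C; B(OiPr)3, −78 °C → rt; H2O2, aq NaOH, 0 °C
Reagents that add atoms: hydrogen peroxide, OO
Why: The hydrogen flanked by the two bromines is the most acidic ring position, so amide-base deprotonation (directed ortho-metalation), borylation and oxidative C–B to C–O conversion should place the future oxygen of position 6 of ring A between the two halogens without regiochemical ambiguity.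

Step 2
Reactants: 4 2,6-dibromo-3,5-dimethoxyphenol
Product: 5 1,3-dibromo-4,6-dimethoxy-2-(methoxymethoxy)benzene
Conditions: MOMCl, iPr2NEt, CH2Cl2, 0 °C → rt
Reagents that add atoms: chloromethyl methyl ether, COCCl
Why: Williamson-type O-alkylation of the acidic phenol installs an acetal that withstands organolithiums, copper and carbonate bases and is later removed by acid.

Step 3
Reactants: 5 1,3-dibromo-4,6-dimethoxy-2-(methoxymethoxy)benzene
Product: 8 3-bromo-4,6-dimethoxy-2-(methoxymethoxy)phenol, via aryllithium 6 (not isolated), via boronate ester 7 (not isolated)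
Conditions: n-BuLi (1.0 equiv), THF, −78 °C; B(OMe)3, −78 °C → rt; H2O2, aq NaOH, 0 °C
Reagents that add atoms: hydrogen peroxide, OO
Why: Bromine–lithium exchange on the symmetric dibromide should stop after one exchange because the chelated aryllithium does not exchange again, and borylation–oxidation then gives a single monophenol whichever bromine reacts.

Step 4
Reactants: 8 3-bromo-4,6-dimethoxy-2-(methoxymethoxy)phenol; 9 3,5-dimethoxyphenylboronic acid
Product: 10 1-bromo-3-(3,5-dimethoxyphenoxy)-4,6-dimethoxy-2-(methoxymethoxy)benzene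
Conditions: Cu(OAc)2, pyridine, 4 Å MS, CH2Cl2, air, rt
Reagents that add atoms: none
Why: Chan–Lam oxidative coupling of a phenol with an unhindered, electron-rich arylboronic acid runs at room temperature, accepts 2,6-disubstituted phenols and leaves the aryl bromide untouched, so ring E is attached here to the oxygen on position 1 of ring A.

Step 5
Reactants: 10 1-bromo-3-(3,5-dimethoxyphenoxy)-4,6-dimethoxy-2-(methoxymethoxy)benzene
Product: 13 3-(3,5-dimethoxyphenoxy)-4,6-dimethoxy-2-(methoxymethoxy)phenol, via aryllithium 11 (not isolated), via boronate ester 12 (not isolated)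
Conditions: n-BuLi, THF, −78 °C; B(OMe)3, −78 °C → rt; H2O2, aq NaOH, 0 °C
Reagents that add atoms: hydrogen peroxide, OO
Why: Bromine–lithium exchange is far faster than any ring deprotonation at −78 °C, and borylation–oxidation turns the last bromine into the free hydroxyl on position 5 of ring A, next to the protected oxygen on position 6.

**Ring B (steps 6–9)**

Step 6
Reactants: 14 1-fluoro-3,5-dimethoxybenzene
Product: 16 2-fluoro-4,6-dimethoxybenzaldehyde, via iminium chloride 15 (not isolated)
Conditions: POCl3, DMF, 0 → 70 °C; then H2O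
Reagents that add atoms: N,N-dimethylformamide, CN(C)C=O; water, O
Why: Vilsmeier–Haack formylation of a 5-substituted 1,3-dimethoxybenzene should occur para to one methoxy group and ortho to fluorine, the less hindered activated site, and not between the two methoxy groups.

Step 7
Reactants: 16 2-fluoro-4,6-dimethoxybenzaldehyde
Product: 17 2-fluoro-6-hydroxy-4-methoxybenzaldehyde
Conditions: BCl3, CH2Cl2, −78 → 0 °C; H2O
Reagents that add atoms: none
Why: BCl3 chelates between the aldehyde oxygen and the ortho methoxy oxygen, so chelation-controlled ether cleavage should remove only the methyl group ortho to the carbonyl.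

Step 8
Reactants: 17 2-fluoro-6-hydroxy-4-methoxybenzaldehyde
Product: 18 3-bromo-2-fluoro-6-hydroxy-4-methoxybenzaldehyde
Conditions: NBS, MeCN, 0 °C → rt
Reagents that add atoms: N-bromosuccinimide, O=C1CCC(=O)N1Br
Why: Electrophilic aromatic bromination is directed para to the free phenol and ortho to the methoxy group, the usual outcome for 4-alkoxysalicylaldehydes, which puts bromine on the carbon that becomes position 1 of ring B.

Step 9
Reactants: 18 3-bromo-2-fluoro-6-hydroxy-4-methoxybenzaldehyde
Product: 19 3-bromo-2-fluoro-4-methoxy-6-(methoxymethoxy)benzaldehyde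
Conditions: MOMCl, iPr2NEt, CH2Cl2, 0 °C → rt
Reagents that add atoms: chloromethyl methyl ether, COCCl
Why: O-Alkylation masks the phenol so that no phenoxide deactivates the ring in the coming substitution and so that one acid treatment later frees both hydroxyls together.

**Union, benzofuran and dioxin (steps 10–13)**

Step 10
Reactants: 13 3-(3,5-dimethoxyphenoxy)-4,6-dimethoxy-2-(methoxymethoxy)phenol; 19 3-bromo-2-fluoro-4-methoxy-6-(methoxymethoxy)benzaldehyde
Product: 20 3-bromo-2-[3-(3,5-dimethoxyphenoxy)-4,6-dimethoxy-2-(methoxymethoxy)phenoxy]-4-methoxy-6-(methoxymethoxy)benzaldehyde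
Conditions: K2CO3, DMF, 90 °C
Reagents that add atoms: none
Why: Nucleophilic aromatic substitution (addition–elimination) of the fluoride ortho to the formyl group by the phenoxide of 13 is favoured because both alkoxy groups of the electrophile are meta to the reacting carbon and the ortho bromine helps inductively, and since the oxygen on position 6 of ring A is blocked, only the oxygen on position 5 of ring A can bond to position 6 of ring B.

Step 11
Reactants: 20 diaryl ether aldehyde
Product: 21 methyl enol ether of 20 (the formyl group replaced by a 2-methoxyethenyl group; E/Z mixture)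
Conditions: Ph3P(CH2OMe)Cl, KOtBu, THF, 0 °C → rt
Reagents that add atoms: (methoxymethyl)triphenylphosphonium chloride, COC[P+](c1ccccc1)(c1ccccc1)c1ccccc1.[Cl-]
Why: Wittig olefination with the methoxymethylene ylide homologates the non-enolisable aldehyde to an enol ether without touching the aryl bromide or the acetals, and the alkene geometry is of no consequence.

Step 12
Reactants: 21 methyl enol ether
Product: 24 2-[(5-bromo-6-methoxy-1-benzofuran-4-yl)oxy]-6-(3,5-dimethoxyphenoxy)-3,5-dimethoxyphenol, via arylacetaldehyde 22 (not isolated), via lactol 23 (not isolated)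
Conditions: 3 M aq HCl, THF, 55 °C
Reagents that add atoms: none
Why: Aqueous acid cleaves both methoxymethyl acetals and hydrolyses the enol ether to the arylacetaldehyde, whose ortho hydroxyl closes to the five-membered lactol and dehydrates to the benzofuran (acid-catalysed cyclodehydration), which also removes the activating carbonyl before the base-mediated ring closure so that no Smiles rearrangement can scramble the dioxin regiochemistry.

Step 13
Reactants: 24 bromobenzofuranyl aryl ether phenol
Product: 25 dibenzodioxin-fused benzofuran (rings A, B and E; furan fused at positions 4 and 5 of ring B; methoxy groups at positions 2 and 4 of ring A, at position 2 of ring B and on ring E; both furan carbons C–H)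
Conditions: CuI (cat.), N,N-dimethylglycine (cat.), Cs2CO3, 1,4-dioxane, 100 °C
Reagents that add atoms: none
Why: Intramolecular Ullmann diaryl ether synthesis with monovalent copper closes the six-membered dioxin ring between the phenoxide on position 6 of ring A and the bromide on position 1 of ring B, the intramolecular setting compensating for the hindered, electron-rich partners.

**Cyclobutenone precursor (steps 14–16)**

Step 14
Reactants: 26 diisopropyl squarate
Product: 28 3-isopropoxycyclobut-3-ene-1,2-dione, via hydroxycyclobutenone 27 (not isolated)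
Conditions: LiAlH(OtBu)3, THF, −78 → −20 °C; then conc. aq HCl, CH2Cl2, rt
Reagents that add atoms: none
Why: Hydride addition to one carbonyl of the squarate, then acid-mediated 1,3-transposition of the allylic hydroxyl with loss of isopropanol, is the established way to the hydrogen-substituted alkoxycyclobutenedione.

Step 15
Reactants: 25 dibenzodioxin-fused benzofuran; 28 3-isopropoxycyclobut-3-ene-1,2-dione
Product: 30 4-hydroxy-3-isopropoxy-4-(benzofuran-C1-yl)cyclobut-2-en-1-one of 25 (racemic), via 2-lithiobenzofuran 29 (not isolated)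
Conditions: n-BuLi, THF, −78 °C; then 28, THF, −78 °C; aq NH4Cl
Reagents that add atoms: none
Why: The furan C1–H is the kinetically most acidic position and is lithiated at −78 °C before any methoxy-directed ring metalation, and the aryllithium adds 1,2 to the more electrophilic ketone of 28 (the one that is not a vinylogous ester carbonyl), giving the quaternary carbinol as a racemate because nothing chiral is present.

Step 16
Reactants: 30 hydroxycyclobutenone
Product: 31 4-(tert-butyldimethylsilyloxy)-3-isopropoxycyclobut-2-en-1-one carried on furan carbon C1 of 25 (racemic)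
Conditions: TBSOTf, 2,6-lutidine, CH2Cl2, −78 → 0 °C
Reagents that add atoms: tert-butyldimethylsilyl trifluoromethanesulfonate, CC(C)(C)[Si](C)(C)OS(=O)(=O)C(F)(F)F
Why: Silyl triflate with a hindered pyridine base silylates the tertiary alcohol, which prevents lactone formation from the later ketene and marks the future C2 oxygen.

**Ring C and completion (steps 17–21)**

Step 17
Reactants: 31 silyloxycyclobutenone
Product: 34 dibenzodioxin-fused dibenzofuran with C5–OH free, C2–O-silyl and C3–O-isopropyl, via dienylketene 32 (not isolated), via cyclohexadienone 33 (not isolated)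
Conditions: toluene (degassed, dilute), 110 °C
Reagents that add atoms: none
Why: Heating triggers a four-electron conrotatory electrocyclic opening of the cyclobutenone, breaking the bond between the carbonyl carbon and the silyloxy-bearing carbon, to dienylketene 32 in which the ketene C5=C4, the enol ether C3=C2 and the furan C1=C6 bond form a hexatriene. A thermal six-electron disrotatory electrocyclization then joins ketene carbon C5 to furan carbon C6 and the resulting cyclohexadienone 33 tautomerises to the phenol, so ring C is closed as a six-membered carbocycle by a pericyclic mode. The closest known reaction type is the thermal ring expansion of 4-aryl- and 4-heteroaryl-4-oxygenated cyclobutenones to hydroquinone derivatives (Moore rearrangement). No stereocentre is formed and the carbinol stereocentre of racemic 31 is erased on aromatisation. The step needs the ketene to form cis to the benzofuran, which the torquoselectivity of the opening secures because the silyloxy donor rotates outward and the heteroaryl group inward, and the site of closure is fixed because C6 is the only carbon ortho to the point of attachment. The silyl group stays on the C2 oxygen while the C5 oxygen emerges as a free phenol, which differentiates the two para oxygens.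

Step 18
Reactants: 34 C5 phenol
Product: 35 C5 methyl ether of 34 (C2–O-silyl retained)
Conditions: MeI, K2CO3, acetone, 45 °C
Reagents that add atoms: iodomethane, CI
Why: Williamson O-methylation of the only free phenol under mild carbonate conditions in acetone should leave the aryl silyl ether at C2 intact.

Step 19
Reactants: 35 C2 silyl ether
Product: 36 C2 phenol (C5–OMe, C3–O-isopropyl)
Conditions: Bu4NF, AcOH, THF, 0 °C
Reagents that add atoms: none
Why: Fluoride-induced cleavage of the aryl silyl ether, buffered with acetic acid to keep the electron-rich phenoxide from oxidising, frees the C2 hydroxyl alone.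

Step 20
Reactants: 36 C2 phenol; 9 3,5-dimethoxyphenylboronic acid
Product: 37 fully O-alkylated phlorofucofuroeckol A (eight methyl ethers, C3 isopropyl ether)
Conditions: Cu(OAc)2, pyridine, 4 Å MS, CH2Cl2, air, rt
Reagents that add atoms: none
Why: Chan–Lam coupling arylates the C2 phenol under neutral room-temperature conditions that a doubly ortho-substituted, oxidation-prone phenol tolerates better than a hot basic Ullmann coupling.

Step 21
Reactants: 37 fully O-alkylated phlorofucofuroeckol A
Product: 38 phlorofucofuroeckol A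
Conditions: BBr3 (excess), CH2Cl2, −78 °C → rt; then MeOH/H2O
Reagents that add atoms: none
Why: BBr3 cleaves aryl methyl and isopropyl ethers by Lewis acid–base complexation and bromide attack on the alkyl group while leaving diaryl ether, dioxin and furan C–O bonds intact, so all nine hydroxyls should be released in one operation.

**Compound list**

1 | 1,5-dibromo-2,4-dimethoxybenzene | COc1cc(OC)c(Br)cc1Br | starting material
2 | (2,6-dibromo-3,5-dimethoxyphenyl)lithium | [Li]c1c(Br)c(OC)cc(OC)c1Br | intermediate
3 | diisopropyl (2,6-dibromo-3,5-dimethoxyphenyl)boronate | CC(C)OB(OC(C)C)c1c(Br)c(OC)cc(OC)c1Br | intermediate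
4 | 2,6-dibromo-3,5-dimethoxyphenol | Oc1c(Br)c(OC)cc(OC)c1Br | intermediate
5 | 1,3-dibromo-4,6-dimethoxy-2-(methoxymethoxy)benzene | COCOc1c(Br)c(OC)cc(OC)c1Br | intermediate
6 | [3-bromo-4,6-dimethoxy-2-(methoxymethoxy)phenyl]lithium | [Li]c1c(OC)cc(OC)c(Br)c1OCOC | intermediate
7 | dimethyl [3-bromo-4,6-dimethoxy-2-(methoxymethoxy)phenyl]boronate | COB(OC)c1c(OC)cc(OC)c(Br)c1OCOC | intermediate
8 | 3-bromo-4,6-dimethoxy-2-(methoxymethoxy)phenol | Oc1c(OC)cc(OC)c(Br)c1OCOC | intermediate
9 | 3,5-dimethoxyphenylboronic acid | COc1cc(OC)cc(B(O)O)c1 | starting material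
10 | 1-bromo-3-(3,5-dimethoxyphenoxy)-4,6-dimethoxy-2-(methoxymethoxy)benzene | COCOc1c(Br)c(OC)cc(OC)c1Oc1cc(OC)cc(OC)c1 | intermediate
11 | [3-(3,5-dimethoxyphenoxy)-4,6-dimethoxy-2-(methoxymethoxy)phenyl]lithium | [Li]c1c(OC)cc(OC)c(Oc2cc(OC)cc(OC)c2)c1OCOC | intermediate
12 | dimethyl [3-(3,5-dimethoxyphenoxy)-4,6-dimethoxy-2-(methoxymethoxy)phenyl]boronate | COB(OC)c1c(OC)cc(OC)c(Oc2cc(OC)cc(OC)c2)c1OCOC | intermediate
13 | 3-(3,5-dimethoxyphenoxy)-4,6-dimethoxy-2-(methoxymethoxy)phenol | Oc1c(OC)cc(OC)c(Oc2cc(OC)cc(OC)c2)c1OCOC | intermediate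
14 | 1-fluoro-3,5-dimethoxybenzene | COc1cc(F)cc(OC)c1 | starting material
15 | N-[(2-fluoro-4,6-dimethoxyphenyl)methylidene]-N-methylmethanaminium chloride | COc1cc(F)c(C=[N+](C)C)c(OC)c1.[Cl-] | intermediate
16 | 2-fluoro-4,6-dimethoxybenzaldehyde | COc1cc(F)c(C=O)c(OC)c1 | intermediate
17 | 2-fluoro-6-hydroxy-4-methoxybenzaldehyde | COc1cc(O)c(C=O)c(F)c1 | intermediate
18 | 3-bromo-2-fluoro-6-hydroxy-4-methoxybenzaldehyde | COc1cc(O)c(C=O)c(F)c1Br | intermediate
19 | 3-bromo-2-fluoro-4-methoxy-6-(methoxymethoxy)benzaldehyde | COCOc1cc(OC)c(Br)c(F)c1C=O | intermediate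
20 | 3-bromo-2-[3-(3,5-dimethoxyphenoxy)-4,6-dimethoxy-2-(methoxymethoxy)phenoxy]-4-methoxy-6-(methoxymethoxy)benzaldehyde | O=Cc1c(OCOC)cc(OC)c(Br)c1Oc1c(OC)cc(OC)c(Oc2cc(OC)cc(OC)c2)c1OCOC | intermediate
21 | methyl enol ether of 20, 2-methoxyethenyl in place of formyl (E/Z mixture, E drawn) | CO/C=C/c1c(OCOC)cc(OC)c(Br)c1Oc1c(OC)cc(OC)c(Oc2cc(OC)cc(OC)c2)c1OCOC | intermediate
22 | 2-{3-bromo-2-[3-(3,5-dimethoxyphenoxy)-2-hydroxy-4,6-dimethoxyphenoxy]-6-hydroxy-4-methoxyphenyl}acetaldehyde | O=CCc1c(O)cc(OC)c(Br)c1Oc1c(OC)cc(OC)c(Oc2cc(OC)cc(OC)c2)c1O | intermediate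
23 | 5-bromo-4-[3-(3,5-dimethoxyphenoxy)-2-hydroxy-4,6-dimethoxyphenoxy]-6-methoxy-2,3-dihydro-1-benzofuran-2-ol (racemic) | O[C@H]1Cc2c(Oc3c(OC)cc(OC)c(Oc4cc(OC)cc(OC)c4)c3O)c(Br)c(OC)cc2O1 | intermediate
24 | 2-[(5-bromo-6-methoxy-1-benzofuran-4-yl)oxy]-6-(3,5-dimethoxyphenoxy)-3,5-dimethoxyphenol | COc1cc2occc2c(Oc2c(OC)cc(OC)c(Oc3cc(OC)cc(OC)c3)c2O)c1Br | intermediate
25 | dibenzodioxin-fused benzofuran: ring A with 3,5-dimethoxyphenoxy at position 1 and methoxy at positions 2 and 4, ring B with methoxy at position 2 and the furan fused through position 4 (O) and position 5 (C), furan carbons unsubstituted | COc1cc(OC)cc(Oc2c(OC)cc(OC)c3c2Oc2c(OC)cc4occc4c2O3)c1 | intermediate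
26 | diisopropyl squarate (3,4-diisopropoxycyclobut-3-ene-1,2-dione) | CC(C)OC1=C(OC(C)C)C(=O)C1=O | starting material
27 | 4-hydroxy-2,3-diisopropoxycyclobut-2-en-1-one (racemic) | CC(C)OC1=C(OC(C)C)[C@@H](O)C1=O | intermediate
28 | 3-isopropoxycyclobut-3-ene-1,2-dione | CC(C)OC1=CC(=O)C1=O | intermediate
29 | 25 lithiated at furan carbon C1 | COc1cc(OC)cc(Oc2c(OC)cc(OC)c3c2Oc2c(OC)cc4oc([Li])cc4c2O3)c1 | intermediate
30 | 4-hydroxy-3-isopropoxycyclobut-2-en-1-one bonded through its ring carbon 4 to furan carbon C1 of 25 (racemic) | COc1cc(OC)cc(Oc2c(OC)cc(OC)c3c2Oc2c(OC)cc4oc([C@]5(O)C(OC(C)C)=CC5=O)cc4c2O3)c1 | intermediate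
31 | 4-(tert-butyldimethylsilyloxy)-3-isopropoxycyclobut-2-en-1-one bonded through its ring carbon 4 to furan carbon C1 of 25 (racemic) | COc1cc(OC)cc(Oc2c(OC)cc(OC)c3c2Oc2c(OC)cc4oc([C@]5(O[Si](C)(C)C(C)(C)C)C(OC(C)C)=CC5=O)cc4c2O3)c1 | intermediate
32 | dienylketene: furan C1 bearing a 1-silyloxy-2-isopropoxybuta-1,3-dien-4-one chain with the ketene cis to the benzofuran | COc1cc(OC)cc(Oc2c(OC)cc(OC)c3c2Oc2c(OC)cc4oc(/C(O[Si](C)(C)C(C)(C)C)=C(\C=C=O)OC(C)C)cc4c2O3)c1 | intermediate
33 | cyclohexa-2,4-dienone tautomer of 34 (C5 ketone, C6 sp3 C–H; racemic) | COc1cc(OC)cc(Oc2c(OC)cc(OC)c3c2Oc2c(OC)cc4OC5=C(O[Si](C)(C)C(C)(C)C)C(OC(C)C)=CC(=O)[C@H]5c4c2O3)c1 | intermediate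
34 | dibenzodioxin-fused dibenzofuran with C5–OH, C2–O-tert-butyldimethylsilyl, C3–O-isopropyl | COc1cc(OC)cc(Oc2c(OC)cc(OC)c3c2Oc2c(OC)cc4oc5c(O[Si](C)(C)C(C)(C)C)c(OC(C)C)cc(O)c5c4c2O3)c1 | intermediate
35 | C5 methyl ether of 34 | COc1cc(OC)cc(Oc2c(OC)cc(OC)c3c2Oc2c(OC)cc4oc5c(O[Si](C)(C)C(C)(C)C)c(OC(C)C)cc(OC)c5c4c2O3)c1 | intermediate
36 | C2 phenol (C5–OMe, C3–O-isopropyl) | COc1cc(OC)cc(Oc2c(OC)cc(OC)c3c2Oc2c(OC)cc4oc5c(O)c(OC(C)C)cc(OC)c5c4c2O3)c1 | intermediate
37 | phlorofucofuroeckol A octamethyl ether C3 isopropyl ether | COc1cc(OC)cc(Oc2c(OC)cc(OC)c3c2Oc2c(OC)cc4oc5c(Oc6cc(OC)cc(OC)c6)c(OC(C)C)cc(OC)c5c4c2O3)c1 | intermediate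
38 | phlorofucofuroeckol A | Oc1cc(O)cc(Oc2c(O)cc(O)c3c2Oc2c(O)cc4oc5c(Oc6cc(O)cc(O)c6)c(O)cc(O)c5c4c2O3)c1 | target

**Step count**

Total: 21 steps. Longest linear sequence: 16 steps (steps 1–5, 10–13, 15–21); steps 6–9 and step 14 are side branches.

**Steps most likely to fail**

Step 17 (ring expansion). The thermolysis may be accompanied by loss or transfer of the silyl group and air oxidation of the electron-rich hydroquinone monoether, which would erase the difference between the C2 and C5 oxygens. The fallback sets out from hydroxycyclobutenone 30, without silylation, and accepts the quinone. Heating 30 in xylene at 140 °C and then stirring with Ag2O in air should give the ring C 1,4-quinone (C2 and C5 carbonyls, C3 isopropoxy) F1. Reduction with Na2S2O4 in THF/water gives the C2,C5-hydroquinone F2. iPr3SiCl and imidazole in DMF at 0 °C should silylate the hydroxyl with a free ortho position (C5, next to C4–H) to give the C5 triisopropylsilyl ether with free C2–OH F3. Chan–Lam coupling with 9 gives the C2 3,5-dimethoxyphenyl ether F4. Bu4NF gives the C5 phenol F5, and BBr3 then cleaves all alkyl ethers; the fallback comes back to the route at target 38.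

Step 10 (diaryl ether by substitution). Four ortho substituents crowd the forming C–O bond, so the substitution may stall, and at the temperature then needed the hindered phenoxide may add reversibly to the aldehyde or the aldehyde may degrade. The fallback sets out from aldehyde 19 and swaps the activating group for a slimmer, linear nitrile. I2 and aqueous NH3 in THF convert 19 into 3-bromo-2-fluoro-4-methoxy-6-(methoxymethoxy)benzonitrile F6. Substitution with 13 (K2CO3, DMF) gives the diaryl ether nitrile F7. iBu2AlH in toluene at −78 °C followed by cold dilute acid hydrolysis of the aldimine returns to the route at aldehyde 20.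

Step 13 (dioxin closure). Insertion of copper into the hindered, electron-rich carbon–bromine bond at position 1 of ring B may be slow, so that protodebromination or intermolecular etherification competes. The fallback sets out from bromophenol 24 and reverses the polarity at that carbon. Miyaura borylation (PdCl2(dppf), bis(pinacolato)diboron, KOAc, 1,4-dioxane, 90 °C) gives the ring B pinacol boronate phenol F8. An intramolecular Chan–Lam coupling (Cu(OAc)2, pyridine, 4 Å MS, air, dilute CH2Cl2, rt) then closes the dioxin and returns to the route at 25.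

Further compounds

F1 | step 17 | ring C 1,4-quinone of the dibenzodioxin-fused dibenzofuran (C2 and C5 carbonyls, C3 isopropoxy) | COc1cc(OC)cc(Oc2c(OC)cc(OC)c3c2Oc2c(OC)cc4oc5c(c4c2O3)C(=O)C=C(OC(C)C)C5=O)c1
F2 | step 17 | C2,C5-hydroquinone (C3 isopropoxy) | COc1cc(OC)cc(Oc2c(OC)cc(OC)c3c2Oc2c(OC)cc4oc5c(O)c(OC(C)C)cc(O)c5c4c2O3)c1
F3 | step 17 | C5 triisopropylsilyl ether with free C2–OH | COc1cc(OC)cc(Oc2c(OC)cc(OC)c3c2Oc2c(OC)cc4oc5c(O)c(OC(C)C)cc(O[Si](C(C)C)(C(C)C)C(C)C)c5c4c2O3)c1
F4 | step 17 | C2 3,5-dimethoxyphenyl ether, C5 triisopropylsilyl ether | COc1cc(OC)cc(Oc2c(OC)cc(OC)c3c2Oc2c(OC)cc4oc5c(Oc6cc(OC)cc(OC)c6)c(OC(C)C)cc(O[Si](C(C)C)(C(C)C)C(C)C)c5c4c2O3)c1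
F5 | step 17 | C2 3,5-dimethoxyphenyl ether with free C5–OH | COc1cc(OC)cc(Oc2c(OC)cc(OC)c3c2Oc2c(OC)cc4oc5c(Oc6cc(OC)cc(OC)c6)c(OC(C)C)cc(O)c5c4c2O3)c1
F6 | step 10 | 3-bromo-2-fluoro-4-methoxy-6-(methoxymethoxy)benzonitrile | COCOc1cc(OC)c(Br)c(F)c1C#N
F7 | step 10 | 3-bromo-2-[3-(3,5-dimethoxyphenoxy)-4,6-dimethoxy-2-(methoxymethoxy)phenoxy]-4-methoxy-6-(methoxymethoxy)benzonitrile | N#Cc1c(OCOC)cc(OC)c(Br)c1Oc1c(OC)cc(OC)c(Oc2cc(OC)cc(OC)c2)c1OCOC
F8 | step 13 | 2-{[6-methoxy-5-(4,4,5,5-tetramethyl-1,3,2-dioxaborolan-2-yl)-1-benzofuran-4-yl]oxy}-6-(3,5-dimethoxyphenoxy)-3,5-dimethoxyphenol | COc1cc2occc2c(Oc2c(OC)cc(OC)c(Oc3cc(OC)cc(OC)c3)c2O)c1B1OC(C)(C)C(C)(C)O1
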